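**Retrosynthetic overview**

1. Target 32 ⇐ ester 30 (tert-butyl ester and silyl ether removed last) ⇐ diol 23 + side-chain acid 28 (esterification at the C8 hydroxyl). Numbering C1–C15 follows the elemane skeleton: ring C5–C10, C10 quaternary, C6 and C8 carbinols, C7 carries the acrylate.
2. Key disconnection of 23: the ring bonds C5–C6 and C7–C8 are cut together. The enabling feature is that each ring carbinol is homoallylic to an exocyclic methylene on the neighbouring ring carbon (O–C6–C5–C4=C3H2 and O–C8–C7–C11=C13H2). Both bonds are therefore carbonyl-allylboration retrons, giving allylboronate/masked aldehyde 14 (C8–C9–C10–C5, with the only preset stereocentre C10) and formyl allylboronate 20 (C6–C7).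
3. 14 ⇐ copper-catalysed enantioselective SN2′ alkynylation of phosphate 5 (sets C10), trans-hydrostannation, borylmethylation. 20 ⇐ ynoate 17 by hydroalumination/borylmethylation. 28 ⇐ 3-methylfuran-2(5H)-one 24.
4. Ring formation: the single ring (cyclohexane C5–C10) is formed in the key step, C5–C6 first (intermolecular), then ring closure at C7–C8.

Key step: step 11

Remark: the target is read from its SMILES as (5S,6R,7S,8S,10R) in the elemane numbering; compounds 1, 6, 15 and 24 are taken as commercial.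

**Step 1**
Reactants: 1 4,4-diethoxybut-1-yne
Product: 4 (2E)-5,5-diethoxy-3-methylpent-2-en-1-ol, via alkenylalane 2 (not isolated), via lithium alkenylaluminate 3 (not isolated)
Conditions: Me3Al, Cp2ZrCl2 (25 mol%), CH2Cl2, −20 → 0 °C; n-BuLi, THF/hexane, −78 °C; (CH2O)n, −78 °C → rt
Reagents that add atoms: trimethylaluminium, C[Al](C)C; formaldehyde (as paraformaldehyde), C=O
Why: Negishi zirconium-catalysed carboalumination adds methyl and aluminium syn across the terminal alkyne (methyl to the internal carbon), and hydroxymethylation of the derived aluminate proceeds with retention, which fixes the (E)-trisubstituted alkene; the low temperature should spare the acetal.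

**Step 2**
Reactants: 4 (2E)-5,5-diethoxy-3-methylpent-2-en-1-ol
Product: 5 diethyl (2E)-5,5-diethoxy-3-methylpent-2-en-1-yl phosphate
Conditions: (EtO)2P(O)Cl, Et3N, 4-(dimethylamino)pyridine (cat.), CH2Cl2, 0 °C
Reagents that add atoms: diethyl chlorophosphate, CCOP(=O)(Cl)OCC
Why: O-phosphorylation of a primary allylic alcohol gives the leaving group needed for copper-catalysed allylic substitution.

**Step 3**
Reactants: 5 diethyl (2E)-5,5-diethoxy-3-methylpent-2-en-1-yl phosphate; 6 tert-butyldimethyl(prop-2-yn-1-yloxy)silane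
Product: 8 (R)-tert-butyl{[4-(2,2-diethoxyethyl)-4-methylhex-5-en-2-yn-1-yl]oxy}dimethylsilane, via alkynylalane 7 (not isolated)
Conditions: 6, i-Bu2AlH, Et3N (5 mol%), hexane, 55 °C; then 5, CuCl2·2H2O (2.5 mol%), 1-(2,6-diisopropylphenyl)-4,5-diphenyl-3-(2-sulfonatophenyl)-4,5-dihydro-1H-imidazol-3-ium (3 mol%, the enantiomer that leads to (R)-8), THF, −15 °C
Reagents that add atoms: none
Why: Copper-catalysed enantioselective allylic substitution delivers the alkynyl group SN2′ to the γ-carbon of the (E)-trisubstituted phosphate, creating the quaternary C10 with methyl and vinyl groups; the face is set by the carbene–copper catalyst.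

**Step 4**
Reactants: 8 (R)-tert-butyl{[4-(2,2-diethoxyethyl)-4-methylhex-5-en-2-yn-1-yl]oxy}dimethylsilane
Product: 9 (R)-4-(2,2-diethoxyethyl)-4-methylhex-5-en-2-yn-1-ol
Conditions: Bu4NF, THF, 0 °C
Reagents that add atoms: none
Why: Fluoride desilylation frees the propargylic hydroxyl that directs the next step and leaves the acetal untouched.

**Step 5**
Reactants: 9 (R)-4-(2,2-diethoxyethyl)-4-methylhex-5-en-2-yn-1-ol
Product: 10 (2Z,4R)-4-(2,2-diethoxyethyl)-4-methyl-2-(tributylstannyl)hexa-2,5-dien-1-ol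
Conditions: Bu3SnH, [Cp*RuCl]4 (2.5 mol%), CH2Cl2, rt
Reagents that add atoms: tributyltin hydride, CCCC[SnH](CCCC)CCCC
Why: Hydroxyl-directed ruthenium-catalysed trans-hydrostannation places tin on the alkyne carbon next to CH2OH and hydrogen trans to it on the carbon next to C10, so the stannyl group ends cis to the quaternary carbon.

**Step 6**
Reactants: 10 (2Z,4R)-4-(2,2-diethoxyethyl)-4-methyl-2-(tributylstannyl)hexa-2,5-dien-1-ol
Product: 11 (2Z,4R)-tert-butyl{[4-(2,2-diethoxyethyl)-4-methyl-2-(tributylstannyl)hexa-2,5-dien-1-yl]oxy}diphenylsilane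
Conditions: t-BuPh2SiCl, imidazole, DMF, rt
Reagents that add atoms: tert-butyl(chloro)diphenylsilane, CC(C)(C)[Si](Cl)(c1ccccc1)c1ccccc1
Why: Silylation of the primary alcohol with an acid-stable silyl group that should survive the aqueous acid phase of the key step.

**Step 7**
Reactants: 11 (2Z,4R)-tert-butyl{[4-(2,2-diethoxyethyl)-4-methyl-2-(tributylstannyl)hexa-2,5-dien-1-yl]oxy}diphenylsilane
Product: 14 (2E,4R)-tert-butyl({4-(2,2-diethoxyethyl)-4-methyl-2-[(4,4,5,5-tetramethyl-1,3,2-dioxaborolan-2-yl)methyl]hexa-2,5-dien-1-yl}oxy)diphenylsilane, via alkenyllithium 12 (not isolated), via borate complex 13 (not isolated)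
Conditions: n-BuLi, THF, −78 °C; ICH2Bpin, −78 °C → rt
Reagents that add atoms: 2-(iodomethyl)-4,4,5,5-tetramethyl-1,3,2-dioxaborolane, ICB1OC(C)(C)C(C)(C)O1
Why: Tin–lithium exchange occurs with retention of alkene geometry, and the alkenyllithium is homologated by a Matteson-type 1,2-metallate shift of its borate complex (iodide leaves), giving the allylboronate with C10 cis to CH2B.

**Step 8**
Reactants: 15 3,3-diethoxyprop-1-yne
Product: 17 tert-butyl 4,4-diethoxybut-2-ynoate, via lithium acetylide 16 (not isolated)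
Conditions: n-BuLi, THF, −78 °C; (t-BuOCO)2O, −78 → 0 °C; aq. NH4Cl
Reagents that add atoms: di-tert-butyl dicarbonate, CC(C)(C)OC(=O)OC(=O)OC(C)(C)C
Why: Acylation of the lithium acetylide with the dicarbonate installs the tert-butyl ester, chosen because it resists lactonisation later.

**Step 9**
Reactants: 17 tert-butyl 4,4-diethoxybut-2-ynoate
Product: 19 tert-butyl (2Z)-4,4-diethoxy-2-[(4,4,5,5-tetramethyl-1,3,2-dioxaborolan-2-yl)methyl]but-2-enoate, via alkenylalane 18 (not isolated)
Conditions: i-Bu2AlH, HMPA, THF, 0 °C; ICH2Bpin, 0 °C → rt; aq. potassium sodium tartrate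
Reagents that add atoms: 2-(iodomethyl)-4,4,5,5-tetramethyl-1,3,2-dioxaborolane, ICB1OC(C)(C)C(C)(C)O1
Why: Conjugate hydroalumination of the ynoate followed by C-alkylation of the α-aluminated enoate is the known entry to 3-substituted 2-(alkoxycarbonyl)allylboronates; CH2B enters cis to the new β-hydrogen, so the acetal carbon ends cis to the ester.

**Step 10**
Reactants: 19 tert-butyl (2Z)-4,4-diethoxy-2-[(4,4,5,5-tetramethyl-1,3,2-dioxaborolan-2-yl)methyl]but-2-enoate
Product: 20 tert-butyl (2Z)-4-oxo-2-[(4,4,5,5-tetramethyl-1,3,2-dioxaborolan-2-yl)methyl]but-2-enoate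
Conditions: Amberlyst-15 (sulfonic acid resin), acetone/H2O, rt; used directly
Reagents that add atoms: water, O
Why: Mild acetal hydrolysis frees the aldehyde; the allylboronate is deactivated by the conjugated ester and formyl groups, so the compound should not add to itself.

**Step 11**
Reactants: 14 (2E,4R)-tert-butyl({4-(2,2-diethoxyethyl)-4-methyl-2-[(4,4,5,5-tetramethyl-1,3,2-dioxaborolan-2-yl)methyl]hexa-2,5-dien-1-yl}oxy)diphenylsilane; 20 tert-butyl (2Z)-4-oxo-2-[(4,4,5,5-tetramethyl-1,3,2-dioxaborolan-2-yl)methyl]but-2-enoate (1.05 equiv)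
Product: 23 tert-butyl 2-[(1R,2R,3S,4R,6S)-3-{3-[(tert-butyldiphenylsilyl)oxy]prop-1-en-2-yl}-4-ethenyl-2,6-dihydroxy-4-methylcyclohexyl]prop-2-enoate, via borate adduct 21 (not isolated), via hydroxy aldehyde 22 (not isolated)
Conditions: (R)-3,3′-bis(2,4,6-triisopropylphenyl)-1,1′-binaphthyl-2,2′-diyl hydrogen phosphate (10 mol%), toluene, −30 → 0 °C; then THF/H2O (10:1), 50 °C; aq. NaHCO3
Reagents that add atoms: water, O
Why: Proposed new method: a one-pot double carbonyl allylboration unites 14 and 20 as a formal [4+2] annulation: the chiral phosphoric acid first catalyses addition of the reactive allylboronate of 14 to the enal aldehyde of 20 through a closed chair (Zimmerman–Traxler) transition state to give borate 21, then, once water is added, hydrolyses the diethyl acetal to aldehyde 22, which is trapped intramolecularly by the ester-substituted allylboronate. The closest known reaction types are the chiral-phosphoric-acid-catalysed allylboration of aldehydes with allyl pinacolboronates, the intramolecular allylboration of formyl-tethered allylboronates to 2-alkenylcycloalkanols, and the thermal or acid-catalysed addition of 2-(alkoxycarbonyl)allylboronates to aldehydes; what is new is their combination in one flask with in situ release of the second aldehyde. The cyclohexane is closed at C7–C8 by 6-exo-trig attack of the allyl γ-carbon on the aldehyde, through a chair carbocycle fused trans to the six-membered boron-containing chair. C5 and C6 are set in the first event: C10 lies cis to CH2B, sits axial in the chair and gives the syn C6-oxygen/C10 relationship, and the (R)-acid is expected to direct the allyl group to the Re face of the aldehyde, overriding the weakly biased quaternary C10. C7 and C8 are set in the second event: C6 lies cis to the ester, so allylic 1,3-strain keeps H6 in the alkene plane and the new bond forms anti to the C6 oxygen (C11 trans to O6), while C6 trans to CH2B sits equatorial in the chair and makes O8 trans to C11, with the C6, C7 and C8 substituents all equatorial in the forming ring. The step needs chemoselectivity between two aldehydes and two allylboronates: the C8 aldehyde stays masked as its acetal until the first addition is over, the allylboronate of 20 is deactivated by the conjugated ester and formyl groups until C6 has become sp3, and the tert-butyl ester suppresses butenolide formation from the (Z)-γ-oxy enoate.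

**Step 12**
Reactants: 24 3-methylfuran-2(5H)-one
Product: 27 4-methoxybenzyl (2Z)-4-acetoxy-2-methylbut-2-enoate, via potassium salt 25 (not isolated), via hydroxy ester 26 (not isolated)
Conditions: KOH, MeOH/H2O, rt, then evaporation; 4-MeOC6H4CH2Cl, DMF, rt; Ac2O, pyridine, 0 °C → rt
Reagents that add atoms: potassium hydroxide, [K+].[OH-]; 4-methoxybenzyl chloride, COc1ccc(CCl)cc1; acetic anhydride, CC(=O)OC(C)=O
Why: Lactone saponification, carboxylate O-alkylation and O-acetylation; the (Z)-geometry is inherited from the butenolide ring, and the hydroxyl is capped before an acid that could relactonise is ever present.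

**Step 13**
Reactants: 27 4-methoxybenzyl (2Z)-4-acetoxy-2-methylbut-2-enoate
Product: 28 (2Z)-4-acetoxy-2-methylbut-2-enoic acid
Conditions: CF3CO2H, anisole, CH2Cl2, 0 °C
Reagents that add atoms: none
Why: Acidolysis of the 4-methoxybenzyl ester (benzyl cation trapped by anisole) releases the acid without base, so neither the acetate nor the alkene geometry should be affected.

**Step 14**
Reactants: 23 tert-butyl 2-[(1R,2R,3S,4R,6S)-3-{3-[(tert-butyldiphenylsilyl)oxy]prop-1-en-2-yl}-4-ethenyl-2,6-dihydroxy-4-methylcyclohexyl]prop-2-enoate; 28 (2Z)-4-acetoxy-2-methylbut-2-enoic acid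
Product: 30 tert-butyl 2-[(1S,2R,3S,4R,6S)-6-{[(2Z)-4-acetoxy-2-methylbut-2-enoyl]oxy}-3-{3-[(tert-butyldiphenylsilyl)oxy]prop-1-en-2-yl}-4-ethenyl-2-hydroxy-4-methylcyclohexyl]prop-2-enoate, via mixed anhydride 29 (not isolated)
Conditions: 28, 2,4,6-Cl3C6H2COCl, Et3N, toluene, rt; then 23, toluene, 70 °C
Reagents that add atoms: none
Why: Yamaguchi esterification through the mixed anhydride without a nucleophilic catalyst, conditions known to keep (Z)-2-methylbut-2-enoates from isomerising; the equatorial C8 hydroxyl, flanked by the ring CH2, should react before the C6 hydroxyl, which is flanked by the axial C5 substituent and by C7.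

**Step 15**
Reactants: 30 tert-butyl 2-[(1S,2R,3S,4R,6S)-6-{[(2Z)-4-acetoxy-2-methylbut-2-enoyl]oxy}-3-{3-[(tert-butyldiphenylsilyl)oxy]prop-1-en-2-yl}-4-ethenyl-2-hydroxy-4-methylcyclohexyl]prop-2-enoate
Product: 32 2-[(1S,2R,3S,4R,6S)-6-{[(2Z)-4-acetoxy-2-methylbut-2-enoyl]oxy}-4-ethenyl-2-hydroxy-3-(3-hydroxyprop-1-en-2-yl)-4-methylcyclohexyl]prop-2-enoic acid, via silylated ester 31 (not isolated)
Conditions: Me3SiOTf, 2,6-lutidine, CH2Cl2, 0 °C; then Bu4NF, AcOH, THF, rt; pH 5 buffer
Reagents that add atoms: none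
Why: Silyl triflate with 2,6-lutidine converts the tert-butyl ester into the trimethylsilyl ester under non-protic conditions (with transient silylation of the C6 hydroxyl), and buffered fluoride then removes all silyl groups, so the γ-hydroxy acid is released without strong acid or base that could cause lactonisation or acetate loss.

**Compound list**

1 | 4,4-diethoxybut-1-yne | C#CCC(OCC)OCC | starting material
2 | [(1E)-4,4-diethoxy-2-methylbut-1-en-1-yl]dimethylalumane | CCOC(OCC)C/C(C)=C/[Al](C)C | intermediate (not isolated)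
3 | lithium butyl[(1E)-4,4-diethoxy-2-methylbut-1-en-1-yl]dimethylaluminate | [Li+].CCCC[Al-](C)(C)/C=C(C)/CC(OCC)OCC | intermediate (not isolated)
4 | (2E)-5,5-diethoxy-3-methylpent-2-en-1-ol | CCOC(OCC)C/C(C)=C/CO | intermediate
5 | diethyl (2E)-5,5-diethoxy-3-methylpent-2-en-1-yl phosphate | CCOC(OCC)C/C(C)=C/COP(=O)(OCC)OCC | intermediate
6 | tert-butyldimethyl(prop-2-yn-1-yloxy)silane | C#CCO[Si](C)(C)C(C)(C)C | starting material
7 | {3-[(tert-butyldimethylsilyl)oxy]prop-1-yn-1-yl}bis(2-methylpropyl)alumane | CC(C)C[Al](CC(C)C)C#CCO[Si](C)(C)C(C)(C)C | intermediate (not isolated)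
8 | (R)-tert-butyl{[4-(2,2-diethoxyethyl)-4-methylhex-5-en-2-yn-1-yl]oxy}dimethylsilane | C=C[C@@](C#CCO[Si](C)(C)C(C)(C)C)(C)CC(OCC)OCC | intermediate
9 | (R)-4-(2,2-diethoxyethyl)-4-methylhex-5-en-2-yn-1-ol | C=C[C@@](C#CCO)(C)CC(OCC)OCC | intermediate
10 | (2Z,4R)-4-(2,2-diethoxyethyl)-4-methyl-2-(tributylstannyl)hexa-2,5-dien-1-ol | C=C[C@@](/C=C(/CO)[Sn](CCCC)(CCCC)CCCC)(C)CC(OCC)OCC | intermediate
11 | (2Z,4R)-tert-butyl{[4-(2,2-diethoxyethyl)-4-methyl-2-(tributylstannyl)hexa-2,5-dien-1-yl]oxy}diphenylsilane | C=C[C@@](/C=C(/CO[Si](c1ccccc1)(c1ccccc1)C(C)(C)C)[Sn](CCCC)(CCCC)CCCC)(C)CC(OCC)OCC | intermediate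
12 | [(2E,4R)-1-[(tert-butyldiphenylsilyl)oxy]-4-(2,2-diethoxyethyl)-4-methylhexa-2,5-dien-2-yl]lithium | C=C[C@@](/C=C(/CO[Si](c1ccccc1)(c1ccccc1)C(C)(C)C)[Li])(C)CC(OCC)OCC | intermediate (not isolated)
13 | lithium [(2E,4R)-1-[(tert-butyldiphenylsilyl)oxy]-4-(2,2-diethoxyethyl)-4-methylhexa-2,5-dien-2-yl](iodomethyl)(pinacolato)borate | [Li+].C=C[C@@](/C=C(/CO[Si](c1ccccc1)(c1ccccc1)C(C)(C)C)[B-]1(CI)OC(C)(C)C(C)(C)O1)(C)CC(OCC)OCC | intermediate (not isolated)
14 | (2E,4R)-tert-butyl({4-(2,2-diethoxyethyl)-4-methyl-2-[(4,4,5,5-tetramethyl-1,3,2-dioxaborolan-2-yl)methyl]hexa-2,5-dien-1-yl}oxy)diphenylsilane | C=C[C@@](/C=C(/CO[Si](c1ccccc1)(c1ccccc1)C(C)(C)C)CB1OC(C)(C)C(C)(C)O1)(C)CC(OCC)OCC | intermediate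
15 | 3,3-diethoxyprop-1-yne | C#CC(OCC)OCC | starting material
16 | (3,3-diethoxyprop-1-yn-1-yl)lithium | [Li]C#CC(OCC)OCC | intermediate (not isolated)
17 | tert-butyl 4,4-diethoxybut-2-ynoate | CCOC(OCC)C#CC(=O)OC(C)(C)C | intermediate
18 | tert-butyl (2E)-2-[bis(2-methylpropyl)alumanyl]-4,4-diethoxybut-2-enoate | CCOC(OCC)/C=C(/[Al](CC(C)C)CC(C)C)C(=O)OC(C)(C)C | intermediate (not isolated)
19 | tert-butyl (2Z)-4,4-diethoxy-2-[(4,4,5,5-tetramethyl-1,3,2-dioxaborolan-2-yl)methyl]but-2-enoate | CCOC(OCC)/C=C(/CB1OC(C)(C)C(C)(C)O1)C(=O)OC(C)(C)C | intermediate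
20 | tert-butyl (2Z)-4-oxo-2-[(4,4,5,5-tetramethyl-1,3,2-dioxaborolan-2-yl)methyl]but-2-enoate | O=C/C=C(/CB1OC(C)(C)C(C)(C)O1)C(=O)OC(C)(C)C | intermediate
21 | tert-butyl (2Z,4S,5S,6R)-5-{3-[(tert-butyldiphenylsilyl)oxy]prop-1-en-2-yl}-6-(2,2-diethoxyethyl)-6-methyl-4-[(4,4,5,5-tetramethyl-1,3,2-dioxaborolan-2-yl)oxy]-2-[(4,4,5,5-tetramethyl-1,3,2-dioxaborolan-2-yl)methyl]octa-2,7-dienoate | CC(C)(C)OC(=O)/C(CB1OC(C)(C)C(C)(C)O1)=C\[C@H](OB1OC(C)(C)C(C)(C)O1)[C@H](C(=C)CO[Si](c1ccccc1)(c1ccccc1)C(C)(C)C)[C@@](C)(C=C)CC(OCC)OCC | intermediate (not isolated)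
22 | tert-butyl (2Z,4S,5S,6R)-5-{3-[(tert-butyldiphenylsilyl)oxy]prop-1-en-2-yl}-4-hydroxy-6-methyl-6-(2-oxoethyl)-2-[(4,4,5,5-tetramethyl-1,3,2-dioxaborolan-2-yl)methyl]octa-2,7-dienoate | CC(C)(C)OC(=O)/C(CB1OC(C)(C)C(C)(C)O1)=C\[C@H](O)[C@H](C(=C)CO[Si](c1ccccc1)(c1ccccc1)C(C)(C)C)[C@@](C)(C=C)CC=O | intermediate (not isolated)
23 | tert-butyl 2-[(1R,2R,3S,4R,6S)-3-{3-[(tert-butyldiphenylsilyl)oxy]prop-1-en-2-yl}-4-ethenyl-2,6-dihydroxy-4-methylcyclohexyl]prop-2-enoate | C=C[C@@]1(C)C[C@H](O)[C@@H](C(=C)C(=O)OC(C)(C)C)[C@H](O)[C@@H]1C(=C)CO[Si](c2ccccc2)(c2ccccc2)C(C)(C)C | intermediate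
24 | 3-methylfuran-2(5H)-one | CC1=CCOC1=O | starting material
25 | potassium (2Z)-4-hydroxy-2-methylbut-2-enoate | [K+].[O-]C(=O)/C(C)=C\CO | intermediate (not isolated)
26 | 4-methoxybenzyl (2Z)-4-hydroxy-2-methylbut-2-enoate | COc1ccc(COC(=O)/C(C)=C\CO)cc1 | intermediate (not isolated)
27 | 4-methoxybenzyl (2Z)-4-acetoxy-2-methylbut-2-enoate | COc1ccc(COC(=O)/C(C)=C\COC(C)=O)cc1 | intermediate
28 | (2Z)-4-acetoxy-2-methylbut-2-enoic acid | OC(=O)/C(C)=C\COC(C)=O | intermediate
29 | (2Z)-4-acetoxy-2-methylbut-2-enoic 2,4,6-trichlorobenzoic anhydride | O=C(OC(=O)/C(C)=C\COC(C)=O)c1c(Cl)cc(Cl)cc1Cl | intermediate (not isolated)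
30 | tert-butyl 2-[(1S,2R,3S,4R,6S)-6-{[(2Z)-4-acetoxy-2-methylbut-2-enoyl]oxy}-3-{3-[(tert-butyldiphenylsilyl)oxy]prop-1-en-2-yl}-4-ethenyl-2-hydroxy-4-methylcyclohexyl]prop-2-enoate | C=C[C@@]1(C)C[C@H](OC(=O)/C(C)=C\COC(C)=O)[C@@H](C(=C)C(=O)OC(C)(C)C)[C@H](O)[C@@H]1C(=C)CO[Si](c2ccccc2)(c2ccccc2)C(C)(C)C | intermediate
31 | trimethylsilyl 2-[(1R,2R,3S,4R,6S)-6-{[(2Z)-4-acetoxy-2-methylbut-2-enoyl]oxy}-3-{3-[(tert-butyldiphenylsilyl)oxy]prop-1-en-2-yl}-4-ethenyl-4-methyl-2-[(trimethylsilyl)oxy]cyclohexyl]prop-2-enoate | C=C[C@@]1(C)C[C@H](OC(=O)/C(C)=C\COC(C)=O)[C@@H](C(=C)C(=O)O[Si](C)(C)C)[C@H](O[Si](C)(C)C)[C@@H]1C(=C)CO[Si](c2ccccc2)(c2ccccc2)C(C)(C)C | intermediate (not isolated)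
32 | 2-[(1S,2R,3S,4R,6S)-6-{[(2Z)-4-acetoxy-2-methylbut-2-enoyl]oxy}-4-ethenyl-2-hydroxy-3-(3-hydroxyprop-1-en-2-yl)-4-methylcyclohexyl]prop-2-enoic acid | C=C[C@@]1(C)C[C@H](OC(=O)/C(C)=C\COC(C)=O)[C@@H](C(=C)C(=O)O)[C@H](O)[C@@H]1C(=C)CO | target

**Step count and risks**

Total step count: 15. Longest linear sequence: 10 steps (steps 1–7, 11, 14, 15).

Steps most likely to fail:

1. Step 11 (proposed new method). The first allylboration may be slow because the allylboronate carries a quaternary γ-substituent, which would erode catalyst control of the aldehyde face. Acetal unmasking may begin before the first addition is complete, which would open self-addition of 14. Ring closure may be slow enough for the (Z)-γ-hydroxy enoate to lactonise. The fallback separates the events with known chemistry and sets out from 14 and 20. The same phosphoric-acid-catalysed allylboration is run alone, the borate is hydrolysed on work-up, and the alcohol is silylated at once (Et3SiCl, imidazole) to the C6 triethylsilyl ether acetal F1. Mild acetal hydrolysis (LiBF4, wet MeCN) should give the aldehyde F2. Thermal intramolecular allylboration (toluene, 80 °C) should give the cyclohexanol F3. Selective removal of the triethylsilyl group (HF·pyridine, pyridine, THF, 0 °C) returns to 23.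

2. Step 14. Acylation may not discriminate enough between the C8 and C6 hydroxyls, or heating may isomerise the (Z)-acyl donor to the (E)-isomer. The fallback sets out from 28 and 23 and replaces substrate-controlled mixed-anhydride acylation by catalyst-directed activation of the diol. Acid 28 is converted under neutral conditions (1-chloro-N,N,2-trimethylprop-1-en-1-amine, CH2Cl2, 0 °C) into the acid chloride F4. The syn-1,3-diol 23 is then acylated at room temperature under borinic acid catalysis (2-aminoethyl diphenylborinate 10 mol%, i-Pr2NEt, MeCN), where the diol is bound as a tetracoordinate borinate and the less hindered oxygen reacts. This returns to 30.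

3. Step 9. The alkene geometry may be lost through the aluminium allenolate, or ethoxide may be lost from the γ-acetal during hydride addition. The fallback sets out from 17 and builds the same geometry by syn-hydrometalation and cross-coupling. Hydrostannation (Bu3SnH, Pd(PPh3)4 cat., THF, 0 °C) should give the α-stannyl enoate F5. Iododestannylation (I2, CH2Cl2, 0 °C) should give the α-iodo enoate F6 with retention. Negishi coupling with IZnCH2Bpin (from ICH2Bpin and Zn; Pd(PPh3)4 cat., THF) returns to 19.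

**Further compounds**

F1 | step 11 | tert-butyl (2Z,4S,5S,6R)-5-{3-[(tert-butyldiphenylsilyl)oxy]prop-1-en-2-yl}-6-(2,2-diethoxyethyl)-6-methyl-2-[(4,4,5,5-tetramethyl-1,3,2-dioxaborolan-2-yl)methyl]-4-[(triethylsilyl)oxy]octa-2,7-dienoate | CC(C)(C)OC(=O)/C(CB1OC(C)(C)C(C)(C)O1)=C\[C@H](O[Si](CC)(CC)CC)[C@H](C(=C)CO[Si](c1ccccc1)(c1ccccc1)C(C)(C)C)[C@@](C)(C=C)CC(OCC)OCC
F2 | step 11 | tert-butyl (2Z,4S,5S,6R)-5-{3-[(tert-butyldiphenylsilyl)oxy]prop-1-en-2-yl}-6-methyl-6-(2-oxoethyl)-2-[(4,4,5,5-tetramethyl-1,3,2-dioxaborolan-2-yl)methyl]-4-[(triethylsilyl)oxy]octa-2,7-dienoate | CC(C)(C)OC(=O)/C(CB1OC(C)(C)C(C)(C)O1)=C\[C@H](O[Si](CC)(CC)CC)[C@H](C(=C)CO[Si](c1ccccc1)(c1ccccc1)C(C)(C)C)[C@@](C)(C=C)CC=O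
F3 | step 11 | tert-butyl 2-[(1R,2R,3S,4R,6S)-3-{3-[(tert-butyldiphenylsilyl)oxy]prop-1-en-2-yl}-4-ethenyl-6-hydroxy-4-methyl-2-[(triethylsilyl)oxy]cyclohexyl]prop-2-enoate | C=C[C@@]1(C)C[C@H](O)[C@@H](C(=C)C(=O)OC(C)(C)C)[C@H](O[Si](CC)(CC)CC)[C@@H]1C(=C)CO[Si](c2ccccc2)(c2ccccc2)C(C)(C)C
F4 | step 14 | (2Z)-4-acetoxy-2-methylbut-2-enoyl chloride | O=C(Cl)/C(C)=C\COC(C)=O
F5 | step 9 | tert-butyl (2E)-4,4-diethoxy-2-(tributylstannyl)but-2-enoate | CCOC(OCC)/C=C(/[Sn](CCCC)(CCCC)CCCC)C(=O)OC(C)(C)C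
F6 | step 9 | tert-butyl (2E)-4,4-diethoxy-2-iodobut-2-enoate | CCOC(OCC)/C=C(/I)C(=O)OC(C)(C)C
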